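**Retrosynthetic overview**
- Target 20 ← hydrogenolysis and mono-O-methylation of the symmetric resorcinol 18. The strategy rests on ring A: C1 carries the CH2CH2 bridge to ring B, C2 and C6 the two p-oxybenzyl groups, C3 and C5 the oxygens, C4 a hydrogen. This is the carbon pattern of a tetraketide folded by aldol closure.
- Ring A (the only ring formed; ring B and both benzyl rings are bought) ← aldol closure of chain C2 onto the C7 ketone of tert-butyl 3,5,7-trioxo ester 14, with dehydration and loss of the ester carboxyl. Both benzyl groups already sit on chain C2 and C6.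
- 14 ← ketal hydrolysis of 13 ← acylation (C4–C5 bond) of the dianion of benzylated tert-butyl acetoacetate 11 with the ketal-masked, benzylated β-keto Weinreb amide 9.
- 9 ← ketalisation, C-benzylation and Meldrum's acid homologation of 3-[3-(benzyloxy)phenyl]propanoic acid 3; 11 ← C-benzylation of tert-butyl acetoacetate.

Key step: step 8

Remark: the target has no stereocentre and is achiral, so no enantiocontrol is needed; stereocentres in chain intermediates are carried as mixtures and disappear on aromatisation.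

**Step 1**
Reactants: 1 3-(3-hydroxyphenyl)propanoic acid
Product: 3 3-[3-(benzyloxy)phenyl]propanoic acid, via benzyl 3-[3-(benzyloxy)phenyl]propanoate 2 (not isolated)
Conditions: BnBr (2.3 equiv), K2CO3, DMF, 60 °C; then 2 M NaOH, MeOH, 60 °C; 1 M HCl to pH 2
Reagents that add atoms: benzyl bromide, BrCc1ccccc1
Why: Williamson O-benzylation of phenoxide and carboxylate, then saponification of the benzyl ester, should leave only the aryl benzyl ether.

**Step 2**
Reactants: 3 3-[3-(benzyloxy)phenyl]propanoic acid; 4 Meldrum's acid (2,2-dimethyl-1,3-dioxane-4,6-dione)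
Product: 6 5-[3-(benzyloxy)phenyl]-N-methoxy-N-methyl-3-oxopentanamide, via acyl Meldrum's acid 5 (not isolated)
Conditions: DCC, DMAP (1.2 equiv), CH2Cl2, 0 °C → rt; filter, 1 M HCl wash; then MeNHOMe·HCl, Et3N, toluene, 90 °C
Reagents that add atoms: N,O-dimethylhydroxylamine hydrochloride, CNOC.Cl
Why: Steglich-type C-acylation of Meldrum's acid, then thermal fragmentation to the acylketene and its capture by the hydroxylamine (Meldrum's acid β-keto amide synthesis), should give the β-keto Weinreb amide with loss of acetone and CO2.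

**Step 3**
Reactants: 6 5-[3-(benzyloxy)phenyl]-N-methoxy-N-methyl-3-oxopentanamide; 7 4-(benzyloxy)benzyl chloride
Product: 8 2-[4-(benzyloxy)benzyl]-5-[3-(benzyloxy)phenyl]-N-methoxy-N-methyl-3-oxopentanamide (racemic)
Conditions: NaH (1.05 equiv), THF, 0 °C; then 7 (0.95 equiv), NaI (cat.), rt → 50 °C
Reagents that add atoms: none
Why: SN2 C-alkylation of the sodium enolate of a β-keto amide with a reactive p-alkoxybenzyl halide (Finkelstein-assisted), with the halide limiting to suppress dialkylation; the new centre is racemic and is destroyed later.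

**Step 4**
Reactants: 8 2-[4-(benzyloxy)benzyl]-5-[3-(benzyloxy)phenyl]-N-methoxy-N-methyl-3-oxopentanamide
Product: 9 3-[4-(benzyloxy)phenyl]-2-{2-[2-(3-benzyloxyphenyl)ethyl]-1,3-dioxolan-2-yl}-N-methoxy-N-methylpropanamide (racemic)
Conditions: (TMSOCH2)2, TMSOTf (cat.), CH2Cl2, –78 °C → rt; pyridine, aq. NaHCO3
Reagents that add atoms: 1,2-bis(trimethylsilyloxy)ethane, C[Si](C)(C)OCCO[Si](C)(C)C
Why: Silyl-transfer ketalisation (Noyori conditions) suits hindered α-branched ketones and spares benzyl ethers and the Weinreb amide; masking removes the acidic C–H between the carbonyls so the amide can act as an acyl donor towards a dianion.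

**Step 5**
Reactants: 10 tert-butyl acetoacetate; 7 4-(benzyloxy)benzyl chloride
Product: 11 tert-butyl 2-[4-(benzyloxy)benzyl]-3-oxobutanoate (racemic)
Conditions: 10 (1.5 equiv), NaH, THF, 0 °C; then 7, NaI (cat.), 50 °C
Reagents that add atoms: none
Why: Acetoacetic ester alkylation (SN2 of the sodium enolate), with excess 10 to favour monoalkylation; the centre is racemic and is lost on aromatisation.

**Step 6**
Reactants: 11 tert-butyl 2-[4-(benzyloxy)benzyl]-3-oxobutanoate; 9 3-[4-(benzyloxy)phenyl]-2-{2-[2-(3-benzyloxyphenyl)ethyl]-1,3-dioxolan-2-yl}-N-methoxy-N-methylpropanamide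
Product: 13 tert-butyl 2-[4-(benzyloxy)benzyl]-7-[4-(benzyloxy)phenyl]-6-{2-[2-(3-benzyloxyphenyl)ethyl]-1,3-dioxolan-2-yl}-3,5-dioxoheptanoate (diastereomer mixture), via dilithium dienolate 12 (not isolated)
Conditions: 11 (1.4 equiv), LDA (2.05 equiv per 11), THF, –78 → 0 °C; then 9, –78 °C → rt; AcOH, –78 °C
Reagents that add atoms: none
Why: Acylation of a β-keto ester dianion at its γ-carbon by a Weinreb amide stops at the chelated tetrahedral adduct, so the 3,5-diketo ester is released only on quench and cannot protonate unreacted dianion; the amide α-C–H is far less acidic than the dianion's conjugate acid, so enolisation with opening of the ketal should not compete.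

**Step 7**
Reactants: 13 tert-butyl 2-[4-(benzyloxy)benzyl]-7-[4-(benzyloxy)phenyl]-6-{2-[2-(3-benzyloxyphenyl)ethyl]-1,3-dioxolan-2-yl}-3,5-dioxoheptanoate
Product: 14 tert-butyl 2,6-bis[4-(benzyloxy)benzyl]-9-[3-(benzyloxy)phenyl]-3,5,7-trioxononanoate (diastereomer and enol-tautomer mixture)
Conditions: 1 M aq. HCl–THF (1:3), rt
Reagents that add atoms: water, O
Why: Acid-catalysed dioxolane hydrolysis through the oxocarbenium ion under dilute aqueous acid at room temperature, conditions that tert-butyl esters and aryl benzyl ethers tolerate and that are too mild to cyclodehydrate the triketone to a pyranone.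

**Step 8**
Reactants: 14 tert-butyl 2,6-bis[4-(benzyloxy)benzyl]-9-[3-(benzyloxy)phenyl]-3,5,7-trioxononanoate
Product: 18 4,6-bis[4-(benzyloxy)benzyl]-5-{2-[3-(benzyloxy)phenyl]ethyl}benzene-1,3-diol, via aldol adduct 15 (not isolated), via cyclohexenedione ester 16 (not isolated), via cyclohexenedione acid 17 (not isolated)
Conditions: Cs2CO3 (2.5 equiv), THF–i-PrOH (4:1), rt → 45 °C; 1 M HCl wash; then TFA–CH2Cl2 (1:5), 0 °C → rt
Reagents that add atoms: none
Why: Proposed new method: carbonate base should form the enolate of chain C2, the only terminal carbon lying between two carbonyls, which adds to the C7 ketone to make the C2–C7 bond (C2–C1 of ring A) and close the six-membered ring in a 6-(enolexo)-exo-trig aldol; E1cB loss of water across C6–C7 then gives the vinylogous-acid anion of 16, a thermodynamic sink that pulls the congested, reversible aldol forward. TFA cleaves the tert-butyl ester, and acid 17, a β-keto acid whose carboxyl sits on the quaternary ring carbon, loses CO2 through the adjacent carbonyl to give the dienol that is resorcinol 18, so aromatisation drives the sequence. The closest known reaction type is the base-mediated aldol aromatisation of 3,5,7-triketo esters to resorcylates, where the ester is kept and a proton is lost; here C2 bears a benzyl group, so the carboxyl must leave instead, as in the stilbene-synthase fold, which has not been shown without an enzyme. The selectivity needed is C2→C7 aldol over Claisen attack of C6 on the ester (opposed by the tert-butyl group and the tertiary C6), over aldol of the bridge-side C8 onto the C3 ketone (C8 is a plain ketone α-CH2, far less acidic than C2) and over O-cyclisation to pyranones (acid-promoted, avoided by completing the base stage first). The three stereocentres of 15 and the two of 14 are erased on aromatisation, so no stereocontrol is required.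

**Step 9**
Reactants: 18 4,6-bis[4-(benzyloxy)benzyl]-5-{2-[3-(benzyloxy)phenyl]ethyl}benzene-1,3-diol
Product: 19 2,4-bis[4-(benzyloxy)benzyl]-3-{2-[3-(benzyloxy)phenyl]ethyl}-5-methoxyphenol
Conditions: MeI (1.0 equiv), K2CO3 (1.1 equiv), acetone, rt; recovered 18 recycled
Reagents that add atoms: iodomethane, CI
Why: Williamson O-methylation; the two hydroxyls of 18 are equivalent by symmetry, so only the degree of methylation has to be controlled, by limiting MeI and recycling the diol.

**Step 10**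
Reactants: 19 2,4-bis[4-(benzyloxy)benzyl]-3-{2-[3-(benzyloxy)phenyl]ethyl}-5-methoxyphenol
Product: 20 2,4-bis(4-hydroxybenzyl)-3-[2-(3-hydroxyphenyl)ethyl]-5-methoxyphenol (target)
Conditions: H2 (1 atm), 10% Pd/C, EtOAc–MeOH, rt
Reagents that add atoms: none
Why: Catalytic hydrogenolysis of the three aryl benzyl ethers; the diarylmethane and bibenzyl C–C bonds and the methyl ether are inert under these conditions.

**Compound list**
1 | 3-(3-hydroxyphenyl)propanoic acid | OC(=O)CCc1cccc(O)c1 | starting material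
2 | benzyl 3-[3-(benzyloxy)phenyl]propanoate | O=C(CCc1cccc(OCc2ccccc2)c1)OCc1ccccc1 | intermediate
3 | 3-[3-(benzyloxy)phenyl]propanoic acid | OC(=O)CCc1cccc(OCc2ccccc2)c1 | intermediate
4 | Meldrum's acid (2,2-dimethyl-1,3-dioxane-4,6-dione) | CC1(C)OC(=O)CC(=O)O1 | starting material
5 | 5-{3-[3-(benzyloxy)phenyl]-1-hydroxypropylidene}-2,2-dimethyl-1,3-dioxane-4,6-dione | CC1(C)OC(=O)C(=C(O)CCc2cccc(OCc3ccccc3)c2)C(=O)O1 | intermediate
6 | 5-[3-(benzyloxy)phenyl]-N-methoxy-N-methyl-3-oxopentanamide | CON(C)C(=O)CC(=O)CCc1cccc(OCc2ccccc2)c1 | intermediate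
7 | 4-(benzyloxy)benzyl chloride | ClCc1ccc(OCc2ccccc2)cc1 | starting material
8 | 2-[4-(benzyloxy)benzyl]-5-[3-(benzyloxy)phenyl]-N-methoxy-N-methyl-3-oxopentanamide (racemic) | CON(C)C(=O)C(Cc1ccc(OCc2ccccc2)cc1)C(=O)CCc1cccc(OCc2ccccc2)c1 | intermediate
9 | 3-[4-(benzyloxy)phenyl]-2-{2-[2-(3-benzyloxyphenyl)ethyl]-1,3-dioxolan-2-yl}-N-methoxy-N-methylpropanamide (racemic) | CON(C)C(=O)C(Cc1ccc(OCc2ccccc2)cc1)C1(CCc2cccc(OCc3ccccc3)c2)OCCO1 | intermediate
10 | tert-butyl acetoacetate | CC(=O)CC(=O)OC(C)(C)C | starting material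
11 | tert-butyl 2-[4-(benzyloxy)benzyl]-3-oxobutanoate (racemic) | CC(=O)C(Cc1ccc(OCc2ccccc2)cc1)C(=O)OC(C)(C)C | intermediate
12 | dilithium dienolate (dianion) of 11 | [Li+].[Li+].C=C([O-])C(Cc1ccc(OCc2ccccc2)cc1)=C([O-])OC(C)(C)C | intermediate
13 | tert-butyl 2-[4-(benzyloxy)benzyl]-7-[4-(benzyloxy)phenyl]-6-{2-[2-(3-benzyloxyphenyl)ethyl]-1,3-dioxolan-2-yl}-3,5-dioxoheptanoate (diastereomer mixture) | CC(C)(C)OC(=O)C(Cc1ccc(OCc2ccccc2)cc1)C(=O)CC(=O)C(Cc1ccc(OCc2ccccc2)cc1)C1(CCc2cccc(OCc3ccccc3)c2)OCCO1 | intermediate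
14 | tert-butyl 2,6-bis[4-(benzyloxy)benzyl]-9-[3-(benzyloxy)phenyl]-3,5,7-trioxononanoate (diastereomer mixture) | CC(C)(C)OC(=O)C(Cc1ccc(OCc2ccccc2)cc1)C(=O)CC(=O)C(Cc1ccc(OCc2ccccc2)cc1)C(=O)CCc1cccc(OCc2ccccc2)c1 | intermediate
15 | tert-butyl 1,3-bis[4-(benzyloxy)benzyl]-2-{2-[3-(benzyloxy)phenyl]ethyl}-2-hydroxy-4,6-dioxocyclohexane-1-carboxylate (diastereomer mixture) | CC(C)(C)OC(=O)C1(Cc2ccc(OCc3ccccc3)cc2)C(=O)CC(=O)C(Cc2ccc(OCc3ccccc3)cc2)C1(O)CCc1cccc(OCc2ccccc2)c1 | intermediate
16 | tert-butyl 1,3-bis[4-(benzyloxy)benzyl]-2-{2-[3-(benzyloxy)phenyl]ethyl}-4,6-dioxocyclohex-2-ene-1-carboxylate (racemic) | CC(C)(C)OC(=O)C1(Cc2ccc(OCc3ccccc3)cc2)C(=O)CC(=O)C(Cc2ccc(OCc3ccccc3)cc2)=C1CCc1cccc(OCc2ccccc2)c1 | intermediate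
17 | 1,3-bis[4-(benzyloxy)benzyl]-2-{2-[3-(benzyloxy)phenyl]ethyl}-4,6-dioxocyclohex-2-ene-1-carboxylic acid (racemic) | OC(=O)C1(Cc2ccc(OCc3ccccc3)cc2)C(=O)CC(=O)C(Cc2ccc(OCc3ccccc3)cc2)=C1CCc1cccc(OCc2ccccc2)c1 | intermediate
18 | 4,6-bis[4-(benzyloxy)benzyl]-5-{2-[3-(benzyloxy)phenyl]ethyl}benzene-1,3-diol | Oc1cc(O)c(Cc2ccc(OCc3ccccc3)cc2)c(CCc2cccc(OCc3ccccc3)c2)c1Cc1ccc(OCc2ccccc2)cc1 | intermediate
19 | 2,4-bis[4-(benzyloxy)benzyl]-3-{2-[3-(benzyloxy)phenyl]ethyl}-5-methoxyphenol | COc1cc(O)c(Cc2ccc(OCc3ccccc3)cc2)c(CCc2cccc(OCc3ccccc3)c2)c1Cc1ccc(OCc2ccccc2)cc1 | intermediate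
20 | 2,4-bis(4-hydroxybenzyl)-3-[2-(3-hydroxyphenyl)ethyl]-5-methoxyphenol (3,3'-dihydroxy-2,6-bis(p-hydroxybenzyl)-5-methoxybibenzyl) | COc1cc(O)c(Cc2ccc(O)cc2)c(CCc2cccc(O)c2)c1Cc1ccc(O)cc1 | target

**Step count**
Total steps: 10. Longest linear sequence: 9 steps (steps 1, 2, 3, 4, 6, 7, 8, 9, 10 from compound 1).

**Steps most likely to fail**

1. Step 8 (proposed new method). The congested aldol may revert before dehydration, closure may take another mode (bridge-side CH2 onto the C3 ketone, or oxygen onto a carbonyl to give pyranones), the chain may cleave by retro-Claisen, or a 1,2-benzyl shift may compete with ester cleavage in the acid stage. The fallback uses the established resorcylate mode on a C2-unsubstituted chain and puts the second benzyl group on afterwards; it sets out from 9 and 10 and returns at 18. Compound 10 is converted with LDA into the dilithium dianion of tert-butyl acetoacetate F1, which is acylated with 9 to give tert-butyl 7-[4-(benzyloxy)phenyl]-6-{2-[2-(3-benzyloxyphenyl)ethyl]-1,3-dioxolan-2-yl}-3,5-dioxoheptanoate F2. Dilute aqueous acid unmasks this to tert-butyl 6-[4-(benzyloxy)benzyl]-9-[3-(benzyloxy)phenyl]-3,5,7-trioxononanoate F3. Carbonate-mediated aldol closure and dehydration should then give tert-butyl 3-[4-(benzyloxy)benzyl]-2-{2-[3-(benzyloxy)phenyl]ethyl}-4,6-dihydroxybenzoate F4. TFA should give 3-[4-(benzyloxy)benzyl]-2-{2-[3-(benzyloxy)phenyl]ethyl}-4,6-dihydroxybenzoic acid F5, which should lose CO2 on gentle warming, as β-resorcylic acids do, to give 4-[4-(benzyloxy)benzyl]-5-{2-[3-(benzyloxy)phenyl]ethyl}benzene-1,3-diol F6. Friedel–Crafts benzylation of F6 with 7 (HFIP, rt, or ZnCl2) at the free position next to the ethyl chain should give 18. The cost is that regiocontrol (this position against the one between the hydroxyls) and over-benzylation then depend on the arene itself.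

2. Step 6. Attack at the hindered, α-branched Weinreb carbonyl may be slow, so that proton transfer or base-induced loss of formaldehyde from the N-methoxy group takes over. The fallback replaces acylation by aldol addition and oxidation; it sets out from 9 and returns at 13. Reduction of 9 with LiAlH4 (THF, –78 → 0 °C) should give 3-[4-(benzyloxy)phenyl]-2-{2-[2-(3-benzyloxyphenyl)ethyl]-1,3-dioxolan-2-yl}propanal F7. Addition of dianion 12 to this much more reactive aldehyde should give tert-butyl 2-[4-(benzyloxy)benzyl]-7-[4-(benzyloxy)phenyl]-6-{2-[2-(3-benzyloxyphenyl)ethyl]-1,3-dioxolan-2-yl}-5-hydroxy-3-oxoheptanoate F8. Dess–Martin oxidation of the β-hydroxy ketone then gives 13.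

3. Step 9. Methylation may run on to the dimethyl ether while diol remains, since nothing but stoichiometry separates the first alkylation from the second. The fallback methylates fully and removes one methyl group selectively; it sets out from 18 and returns at 20. Excess MeI/K2CO3 should give 2,4-bis[4-(benzyloxy)benzyl]-3-{2-[3-(benzyloxy)phenyl]ethyl}-1,5-dimethoxybenzene F9. Hydrogenolysis (H2, Pd/C) should give 2,4-bis(4-hydroxybenzyl)-3-[2-(3-hydroxyphenyl)ethyl]-1,5-dimethoxybenzene F10. Sodium ethanethiolate in hot DMF should then cleave one methyl ether only, because the phenoxide formed deactivates the second, and give 20.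

**Further compounds**
F1 | step 8 | dilithium dianion of tert-butyl acetoacetate | [Li+].[Li+].C=C([O-])C=C([O-])OC(C)(C)C
F2 | step 8 | tert-butyl 7-[4-(benzyloxy)phenyl]-6-{2-[2-(3-benzyloxyphenyl)ethyl]-1,3-dioxolan-2-yl}-3,5-dioxoheptanoate | CC(C)(C)OC(=O)CC(=O)CC(=O)C(Cc1ccc(OCc2ccccc2)cc1)C1(CCc2cccc(OCc3ccccc3)c2)OCCO1
F3 | step 8 | tert-butyl 6-[4-(benzyloxy)benzyl]-9-[3-(benzyloxy)phenyl]-3,5,7-trioxononanoate | CC(C)(C)OC(=O)CC(=O)CC(=O)C(Cc1ccc(OCc2ccccc2)cc1)C(=O)CCc1cccc(OCc2ccccc2)c1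
F4 | step 8 | tert-butyl 3-[4-(benzyloxy)benzyl]-2-{2-[3-(benzyloxy)phenyl]ethyl}-4,6-dihydroxybenzoate | CC(C)(C)OC(=O)c1c(O)cc(O)c(Cc2ccc(OCc3ccccc3)cc2)c1CCc1cccc(OCc2ccccc2)c1
F5 | step 8 | 3-[4-(benzyloxy)benzyl]-2-{2-[3-(benzyloxy)phenyl]ethyl}-4,6-dihydroxybenzoic acid | OC(=O)c1c(O)cc(O)c(Cc2ccc(OCc3ccccc3)cc2)c1CCc1cccc(OCc2ccccc2)c1
F6 | step 8 | 4-[4-(benzyloxy)benzyl]-5-{2-[3-(benzyloxy)phenyl]ethyl}benzene-1,3-diol | Oc1cc(O)c(Cc2ccc(OCc3ccccc3)cc2)c(CCc2cccc(OCc3ccccc3)c2)c1
F7 | step 6 | 3-[4-(benzyloxy)phenyl]-2-{2-[2-(3-benzyloxyphenyl)ethyl]-1,3-dioxolan-2-yl}propanal | O=CC(Cc1ccc(OCc2ccccc2)cc1)C1(CCc2cccc(OCc3ccccc3)c2)OCCO1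
F8 | step 6 | tert-butyl 2-[4-(benzyloxy)benzyl]-7-[4-(benzyloxy)phenyl]-6-{2-[2-(3-benzyloxyphenyl)ethyl]-1,3-dioxolan-2-yl}-5-hydroxy-3-oxoheptanoate | CC(C)(C)OC(=O)C(Cc1ccc(OCc2ccccc2)cc1)C(=O)CC(O)C(Cc1ccc(OCc2ccccc2)cc1)C1(CCc2cccc(OCc3ccccc3)c2)OCCO1
F9 | step 9 | 2,4-bis[4-(benzyloxy)benzyl]-3-{2-[3-(benzyloxy)phenyl]ethyl}-1,5-dimethoxybenzene | COc1cc(OC)c(Cc2ccc(OCc3ccccc3)cc2)c(CCc2cccc(OCc3ccccc3)c2)c1Cc1ccc(OCc2ccccc2)cc1
F10 | step 9 | 2,4-bis(4-hydroxybenzyl)-3-[2-(3-hydroxyphenyl)ethyl]-1,5-dimethoxybenzene | COc1cc(OC)c(Cc2ccc(O)cc2)c(CCc2cccc(O)c2)c1Cc1ccc(O)cc1
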